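Ring B is disconnected across C5–C6 and C9–C10. Ring A, carrying the C3 and C4 stereocentres from a CBS desymmetrisation, enters as the enol triflate of its C5=C10 double bond; C6–C9 enter as a (1Z)-3-siloxydienylstannane. In one operation a Stille coupling forms C5–C6 and the resulting cis-triene C10=C5–C6=C7–C8=C9, whose six carbons are exactly the atoms of ring B, closes by thermal 6π electrocyclization to form C9–C10 and the methyl-bearing quaternary C10; desilylation in the same flask releases the C8 ketone. Hydrogen-atom-transfer reduction, methylenation and a Nozaki–Hiyama–Kishi/dehydration sequence then complete the dienyl butenolide.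

Key step: step 11

Remark: atoms are numbered as in labdanes (ring A = C1–C5, C10; ring B = C5–C10; C11=C12 the bridge on C9; C13–C16 the butenolide; C17 the methylene carbon on C8; C18 methyl and C19 CH2O on C4; C20 methyl on C10); TBS = tert-butyldimethylsilyl, TBDPS = tert-butyldiphenylsilyl.

Step 1
Reactants: 1 2-methylcyclohexane-1,3-dione
Product: 2 2-(hydroxymethyl)-2-methylcyclohexane-1,3-dione
Conditions: 37% aq. CH2O, Et3N (cat.), THF/H2O, 0 → 25 °C
Reagents that add atoms: formaldehyde (C=O)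
Why: Aldol hydroxymethylation of the enolised 2-alkyl-1,3-dione at C2 should give the quaternary adduct; no stereocentre arises because the two carbonyl arms are identical.

Step 2
Reactants: 2 2-(hydroxymethyl)-2-methylcyclohexane-1,3-dione
Product: 3 2-{[(tert-butyldiphenylsilyl)oxy]methyl}-2-methylcyclohexane-1,3-dione
Conditions: t-BuPh2SiCl, imidazole, DMF, 0 → 25 °C
Reagents that add atoms: tert-butyl(chloro)diphenylsilane (CC(C)(C)[Si](Cl)(c1ccccc1)c1ccccc1)
Why: Silylation of the primary alcohol blocks retro-aldol loss of formaldehyde and installs the bulky arm that later directs the reduction and the ring closure.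

Step 3
Reactants: 3 2-{[(tert-butyldiphenylsilyl)oxy]methyl}-2-methylcyclohexane-1,3-dione
Product: 4 (2R,3R)-2-{[(tert-butyldiphenylsilyl)oxy]methyl}-3-hydroxy-2-methylcyclohexan-1-one
Conditions: (S)-Me-CBS (20 mol%), catecholborane, toluene, −60 °C; then MeOH, aq. NaHCO3
Reagents that add atoms: none
Why: CBS reduction distinguishes the two enantiotopic carbonyl groups: hydride should arrive on the face opposite the bulky CH2OTBDPS arm, and the (S)-catalyst should select the carbonyl whose open face gives the R carbinol, which sets C3 (hydroxyl cis to the CH2O arm) and thereby the quaternary C4.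

Step 4
Reactants: 4 (2R,3R)-2-{[(tert-butyldiphenylsilyl)oxy]methyl}-3-hydroxy-2-methylcyclohexan-1-one
Product: 5 (2R,3R)-3-[(tert-butyldimethylsilyl)oxy]-2-{[(tert-butyldiphenylsilyl)oxy]methyl}-2-methylcyclohexan-1-one
Conditions: t-BuMe2SiOTf, 2,6-lutidine, CH2Cl2, −78 → 0 °C
Reagents that add atoms: tert-butyldimethylsilyl trifluoromethanesulfonate (CC(C)(C)[Si](C)(C)OS(=O)(=O)C(F)(F)F)
Why: Silylation with the silyl triflate protects the hindered secondary alcohol next to the quaternary carbon for the enolate steps that follow.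

Step 5
Reactants: 5 (2R,3R)-3-[(tert-butyldimethylsilyl)oxy]-2-{[(tert-butyldiphenylsilyl)oxy]methyl}-2-methylcyclohexan-1-one
Product: 6 (2R,3R,6RS)-3-[(tert-butyldimethylsilyl)oxy]-2-{[(tert-butyldiphenylsilyl)oxy]methyl}-2,6-dimethylcyclohexan-1-one
Conditions: LiN(iPr)2, THF, −78 °C; MeI, −78 → −20 °C
Reagents that add atoms: iodomethane (CI)
Why: Enolate alkylation at the only enolisable α-carbon (the future C10) introduces C20; the new centre is formed as an epimer mixture and becomes sp2 in step 6.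

Step 6
Reactants: 6 (2R,3R,6RS)-3-[(tert-butyldimethylsilyl)oxy]-2-{[(tert-butyldiphenylsilyl)oxy]methyl}-2,6-dimethylcyclohexan-1-one
Product: 7 (5R,6R)-5-[(tert-butyldimethylsilyl)oxy]-6-{[(tert-butyldiphenylsilyl)oxy]methyl}-2,6-dimethylcyclohex-1-en-1-yl trifluoromethanesulfonate
Conditions: KN(SiMe3)2, THF, −78 → 0 °C; PhNTf2, −78 → 25 °C
Reagents that add atoms: N-phenylbis(trifluoromethanesulfonimide) (O=S(=O)(N(c1ccccc1)S(=O)(=O)C(F)(F)F)C(F)(F)F)
Why: Enolate O-sulfonylation: the ketone can enolise only toward the methyl-bearing carbon, so the tetrasubstituted C5=C10 enol triflate is the only possible regioisomer.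

Step 7
Reactants: 8 (Z)-3-iodoprop-2-enoic acid
Product: 9 (Z)-3-iodo-N-methoxy-N-methylprop-2-enamide
Conditions: MeNHOMe·HCl, EDC·HCl, N-methylmorpholine, CH2Cl2, 0 °C
Reagents that add atoms: N,O-dimethylhydroxylamine hydrochloride (CNOC.Cl)
Why: Carbodiimide amide coupling gives the Weinreb amide; at 0 °C acylation should outrun conjugate addition–elimination at the iodo-bearing carbon, so the Z geometry is kept.

Step 8
Reactants: 9 (Z)-3-iodo-N-methoxy-N-methylprop-2-enamide, 10 3-bromo-1,1-dimethoxypropane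
Product: 12 (Z)-1-iodo-6,6-dimethoxyhex-1-en-3-one, via Grignard reagent 11 (not isolated)
Conditions: 10, Mg, THF, 25 °C; then 9, THF, −78 → −20 °C; pH 7 buffer
Reagents that add atoms: none
Why: Weinreb ketone synthesis: the Grignard reagent adds once to the amide carbonyl through the stable magnesium chelate, and at low temperature the alkenyl iodide should survive.

Step 9
Reactants: 12 (Z)-1-iodo-6,6-dimethoxyhex-1-en-3-one
Product: 13 tert-butyl{[(1Z,3Z)-1-iodo-6,6-dimethoxyhexa-1,3-dien-3-yl]oxy}dimethylsilane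
Conditions: t-BuMe2SiOTf, Et3N, CH2Cl2, −78 → 0 °C
Reagents that add atoms: tert-butyldimethylsilyl trifluoromethanesulfonate (CC(C)(C)[Si](C)(C)OS(=O)(=O)C(F)(F)F)
Why: Soft enolisation and O-silylation at the only enolisable α-carbon should give mainly the Z silyl dienol ether (oxygen cis to the chain), which places the C9 chain outward in the later ring closure.

Step 10
Reactants: 13 tert-butyl{[(1Z,3Z)-1-iodo-6,6-dimethoxyhexa-1,3-dien-3-yl]oxy}dimethylsilane
Product: 14 tert-butyl{[(1Z,3Z)-6,6-dimethoxy-1-(trimethylstannyl)hexa-1,3-dien-3-yl]oxy}dimethylsilane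
Conditions: Me3SnSnMe3, Pd(PPh3)4 (5 mol%), toluene, 70 °C
Reagents that add atoms: hexamethylditin (C[Sn](C)(C)[Sn](C)(C)C)
Why: Palladium-catalysed stannylation of the alkenyl iodide proceeds with retention of the Z geometry and avoids a 3-siloxyalkenyllithium that could suffer silyl migration.

Step 11
Reactants: 7 (5R,6R)-5-[(tert-butyldimethylsilyl)oxy]-6-{[(tert-butyldiphenylsilyl)oxy]methyl}-2,6-dimethylcyclohex-1-en-1-yl trifluoromethanesulfonate, 14 tert-butyl{[(1Z,3Z)-6,6-dimethoxy-1-(trimethylstannyl)hexa-1,3-dien-3-yl]oxy}dimethylsilane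
Product: 17 (3R,4R,9R,10S)-3-[(tert-butyldimethylsilyl)oxy]-19-[(tert-butyldiphenylsilyl)oxy]-12,12-dimethoxy-13,14,15,16,17-pentanorlabd-5-en-8-one, via cis-triene 15 (not isolated), via silyl dienol ether 16 (not isolated)
Conditions: Pd2(dba)3 (5 mol%), AsPh3 (40 mol%), CuI (20 mol%), LiCl, NMP, 60 °C; then 150 °C (sealed); then Bu4NF, AcOH, THF, 0 °C
Reagents that add atoms: none
Why: Zerovalent palladium inserts into the C5–OTf bond of 7, copper-assisted transmetalation with 14 and reductive elimination form C5–C6 with retention of the Z geometry at C6=C7, and the cis-triene 15 (C10=C5–C6=C7–C8=C9) then closes at 150 °C by thermal disrotatory 6π electrocyclization to form C9–C10 before fluoride cleaves the silyl dienol ether with kinetic protonation at C7. The closest known reaction type is the tandem Stille coupling/6π electrocyclization, and the closure onto a methyl-bearing triene terminus is that of previtamin D-type trienes. Ring B is the only ring closed, in a six-electron disrotatory mode that uses all six of its atoms. C10 is controlled by ring A, because the bulky CH2OTBDPS arm on C4 should stay equatorial so that C9 bonds to C10 past the axial C18 methyl on the face opposite C19 and leaves C20 cis to C19, while disrotation sets C9 with H9 cis to C20 (the 9-epimer, corrected by equilibration in step 13). The step needs face selectivity at C10 and ring closure that wins over hydrogen shifts: the Z enol ether keeps the C9 chain outward in the transition state, and the [1,7]-hydrogen shift from C20 to C9 is reversible, so its product should drain back through 15.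

Step 12
Reactants: 17 (3R,4R,9R,10S)-3-[(tert-butyldimethylsilyl)oxy]-19-[(tert-butyldiphenylsilyl)oxy]-12,12-dimethoxy-13,14,15,16,17-pentanorlabd-5-en-8-one
Product: 18 (3R,4R,5S,9R,10R)-3-[(tert-butyldimethylsilyl)oxy]-19-[(tert-butyldiphenylsilyl)oxy]-12,12-dimethoxy-13,14,15,16,17-pentanorlabdan-8-one
Conditions: Mn(dpm)3 (10 mol%), PhSiH3, t-BuOOH, i-PrOH, 22 °C
Reagents that add atoms: none
Why: MHAT hydrogenation: hydrogen-atom transfer to C6 gives the tertiary C5 radical, which should take its hydrogen on the face opposite the axial C19 arm and C20 methyl, setting H5 trans to C20 (trans-decalin).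

Step 13
Reactants: 18 (3R,4R,5S,9R,10R)-3-[(tert-butyldimethylsilyl)oxy]-19-[(tert-butyldiphenylsilyl)oxy]-12,12-dimethoxy-13,14,15,16,17-pentanorlabdan-8-one
Product: 20 (3R,4R,5S,9R,10S)-3-[(tert-butyldimethylsilyl)oxy]-19-[(tert-butyldiphenylsilyl)oxy]-12,12-dimethoxy-13,14,15,16-tetranorlabd-8(17)-ene, via C9-equilibrated ketone 19 (not isolated)
Conditions: KOtBu, Ph3PCH3Br, toluene, 25 → 90 °C
Reagents that add atoms: methyltriphenylphosphonium bromide (C[P+](c1ccccc1)(c1ccccc1)c1ccccc1.[Br-])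
Why: tert-Butoxide should first equilibrate C9 (α to the C8 ketone, no β-leaving group) to the epimer with the side chain equatorial, and the Wittig reaction then turns the ketone into the exocyclic C8=C17 methylene, after which C9 is fixed.

Step 14
Reactants: 20 (3R,4R,5S,9R,10S)-3-[(tert-butyldimethylsilyl)oxy]-19-[(tert-butyldiphenylsilyl)oxy]-12,12-dimethoxy-13,14,15,16-tetranorlabd-8(17)-ene
Product: 21 (3R,4R,5S,9R,10S)-3-[(tert-butyldimethylsilyl)oxy]-19-[(tert-butyldiphenylsilyl)oxy]-13,14,15,16-tetranorlabd-8(17)-en-12-al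
Conditions: PPTS, acetone/H2O 9:1, 50 °C
Reagents that add atoms: water (O)
Why: Mild acid-catalysed acetal hydrolysis frees the C12 aldehyde while both silyl ethers and the exocyclic alkene should survive.

Step 15
Reactants: 21 (3R,4R,5S,9R,10S)-3-[(tert-butyldimethylsilyl)oxy]-19-[(tert-butyldiphenylsilyl)oxy]-13,14,15,16-tetranorlabd-8(17)-en-12-al, 22 3-bromofuran-2(5H)-one
Product: 23 (3R,4R,5S,9R,10S,12RS)-3-[(tert-butyldimethylsilyl)oxy]-19-[(tert-butyldiphenylsilyl)oxy]-12-hydroxylabda-8(17),13-dien-16,15-olide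
Conditions: CrCl2, NiCl2 (2 mol%), DMF, 25 °C
Reagents that add atoms: none
Why: Nozaki–Hiyama–Kishi reaction: zerovalent nickel inserts into the alkenyl C–Br bond and the derived alkenylchromium adds chemoselectively to the aldehyde to form C12–C13; the C12 carbinol centre forms as a mixture that is removed in step 16.

Step 16
Reactants: 23 (3R,4R,5S,9R,10S,12RS)-3-[(tert-butyldimethylsilyl)oxy]-19-[(tert-butyldiphenylsilyl)oxy]-12-hydroxylabda-8(17),13-dien-16,15-olide
Product: 24 (3R,4R,5S,9R,10R,11E)-3-[(tert-butyldimethylsilyl)oxy]-19-[(tert-butyldiphenylsilyl)oxy]labda-8(17),11,13-trien-16,15-olide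
Conditions: Ph2S[OC(CF3)2Ph]2, CH2Cl2, 0 → 25 °C
Reagents that add atoms: none
Why: Sulfurane dehydration (alkoxysulfonium formation, then elimination): only the C11 hydrogens are available, so the C11=C12 bond forms in conjugation with the butenolide and should be E.

Step 17
Reactants: 24 (3R,4R,5S,9R,10R,11E)-3-[(tert-butyldimethylsilyl)oxy]-19-[(tert-butyldiphenylsilyl)oxy]labda-8(17),11,13-trien-16,15-olide
Product: 25 (3R,4R,5S,9R,10R,11E)-3,19-dihydroxylabda-8(17),11,13-trien-16,15-olide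
Conditions: HF·pyridine, pyridine, THF, 0 → 40 °C
Reagents that add atoms: none
Why: Fluoride-mediated desilylation removes both silyl ethers under buffered conditions that the dienyl butenolide and the exocyclic alkene should tolerate.

Step 18
Reactants: 25 (3R,4R,5S,9R,10R,11E)-3,19-dihydroxylabda-8(17),11,13-trien-16,15-olide
Product: 26 (3R,4R,5S,9R,10R,11E)-19-acetoxy-3-hydroxylabda-8(17),11,13-trien-16,15-olide
Conditions: AcCl, 2,4,6-collidine, CH2Cl2, −78 → −40 °C
Reagents that add atoms: acetyl chloride (CC(=O)Cl)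
Why: Selective acylation: the primary C19 hydroxyl should react faster than the secondary C3 hydroxyl next to the quaternary C4.

Compound list
1 | 2-methylcyclohexane-1,3-dione | CC1C(=O)CCCC1=O | starting material
2 | 2-(hydroxymethyl)-2-methylcyclohexane-1,3-dione | CC1(CO)C(=O)CCCC1=O | intermediate
3 | 2-{[(tert-butyldiphenylsilyl)oxy]methyl}-2-methylcyclohexane-1,3-dione | CC1(CO[Si](c2ccccc2)(c2ccccc2)C(C)(C)C)C(=O)CCCC1=O | intermediate
4 | (2R,3R)-2-{[(tert-butyldiphenylsilyl)oxy]methyl}-3-hydroxy-2-methylcyclohexan-1-one (hydroxyl cis to the CH2O arm) | O=C1[C@](C)(CO[Si](c2ccccc2)(c2ccccc2)C(C)(C)C)[C@H](O)CCC1 | intermediate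
5 | (2R,3R)-3-[(tert-butyldimethylsilyl)oxy]-2-{[(tert-butyldiphenylsilyl)oxy]methyl}-2-methylcyclohexan-1-one | O=C1[C@](C)(CO[Si](c2ccccc2)(c2ccccc2)C(C)(C)C)[C@H](O[Si](C)(C)C(C)(C)C)CCC1 | intermediate
6 | (2R,3R,6RS)-3-[(tert-butyldimethylsilyl)oxy]-2-{[(tert-butyldiphenylsilyl)oxy]methyl}-2,6-dimethylcyclohexan-1-one (epimer mixture at C6) | O=C1[C@](C)(CO[Si](c2ccccc2)(c2ccccc2)C(C)(C)C)[C@H](O[Si](C)(C)C(C)(C)C)CCC1C | intermediate
7 | (5R,6R)-5-[(tert-butyldimethylsilyl)oxy]-6-{[(tert-butyldiphenylsilyl)oxy]methyl}-2,6-dimethylcyclohex-1-en-1-yl trifluoromethanesulfonate | CC1=C(OS(=O)(=O)C(F)(F)F)[C@](C)(CO[Si](c2ccccc2)(c2ccccc2)C(C)(C)C)[C@H](O[Si](C)(C)C(C)(C)C)CC1 | intermediate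
8 | (Z)-3-iodoprop-2-enoic acid | I/C=C\C(=O)O | starting material
9 | (Z)-3-iodo-N-methoxy-N-methylprop-2-enamide | I/C=C\C(=O)N(C)OC | intermediate
10 | 3-bromo-1,1-dimethoxypropane | BrCCC(OC)OC | starting material
11 | (3,3-dimethoxypropyl)magnesium bromide | Br[Mg]CCC(OC)OC | intermediate
12 | (Z)-1-iodo-6,6-dimethoxyhex-1-en-3-one | I/C=C\C(=O)CCC(OC)OC | intermediate
13 | tert-butyl{[(1Z,3Z)-1-iodo-6,6-dimethoxyhexa-1,3-dien-3-yl]oxy}dimethylsilane | I/C=C\C(O[Si](C)(C)C(C)(C)C)=C\CC(OC)OC | intermediate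
14 | tert-butyl{[(1Z,3Z)-6,6-dimethoxy-1-(trimethylstannyl)hexa-1,3-dien-3-yl]oxy}dimethylsilane | C[Sn](C)(C)/C=C\C(O[Si](C)(C)C(C)(C)C)=C\CC(OC)OC | intermediate
15 | (5R,6R)-1-[(1Z,3Z)-3-(tert-butyldimethylsilyloxy)-6,6-dimethoxyhexa-1,3-dien-1-yl]-5-(tert-butyldimethylsilyloxy)-6-[(tert-butyldiphenylsilyloxy)methyl]-2,6-dimethylcyclohex-1-ene (cis-triene) | CC1=C(/C=C\C(O[Si](C)(C)C(C)(C)C)=C\CC(OC)OC)[C@](C)(CO[Si](c2ccccc2)(c2ccccc2)C(C)(C)C)[C@H](O[Si](C)(C)C(C)(C)C)CC1 | intermediate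
16 | (3R,4R,9R,10S)-3,8-bis[(tert-butyldimethylsilyl)oxy]-19-[(tert-butyldiphenylsilyl)oxy]-12,12-dimethoxy-13,14,15,16,17-pentanorlabda-5,7-diene (C20 cis to C19; H9 cis to C20) | CC(C)(C)[Si](C)(C)OC1=CC=C2[C@](C)(CO[Si](c3ccccc3)(c3ccccc3)C(C)(C)C)[C@H](O[Si](C)(C)C(C)(C)C)CC[C@@]2(C)[C@H]1CC(OC)OC | intermediate
17 | (3R,4R,9R,10S)-3-[(tert-butyldimethylsilyl)oxy]-19-[(tert-butyldiphenylsilyl)oxy]-12,12-dimethoxy-13,14,15,16,17-pentanorlabd-5-en-8-one (9-epi series) | O=C1CC=C2[C@](C)(CO[Si](c3ccccc3)(c3ccccc3)C(C)(C)C)[C@H](O[Si](C)(C)C(C)(C)C)CC[C@@]2(C)[C@H]1CC(OC)OC | intermediate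
18 | (3R,4R,5S,9R,10R)-3-[(tert-butyldimethylsilyl)oxy]-19-[(tert-butyldiphenylsilyl)oxy]-12,12-dimethoxy-13,14,15,16,17-pentanorlabdan-8-one (trans-decalin, 9-epi) | O=C1CC[C@@H]2[C@](C)(CO[Si](c3ccccc3)(c3ccccc3)C(C)(C)C)[C@H](O[Si](C)(C)C(C)(C)C)CC[C@@]2(C)[C@H]1CC(OC)OC | intermediate
19 | (3R,4R,5S,9S,10R)-3-[(tert-butyldimethylsilyl)oxy]-19-[(tert-butyldiphenylsilyl)oxy]-12,12-dimethoxy-13,14,15,16,17-pentanorlabdan-8-one (side chain equatorial) | O=C1CC[C@@H]2[C@](C)(CO[Si](c3ccccc3)(c3ccccc3)C(C)(C)C)[C@H](O[Si](C)(C)C(C)(C)C)CC[C@@]2(C)[C@@H]1CC(OC)OC | intermediate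
20 | (3R,4R,5S,9R,10S)-3-[(tert-butyldimethylsilyl)oxy]-19-[(tert-butyldiphenylsilyl)oxy]-12,12-dimethoxy-13,14,15,16-tetranorlabd-8(17)-ene | C=C1CC[C@@H]2[C@](C)(CO[Si](c3ccccc3)(c3ccccc3)C(C)(C)C)[C@H](O[Si](C)(C)C(C)(C)C)CC[C@@]2(C)[C@@H]1CC(OC)OC | intermediate
21 | (3R,4R,5S,9R,10S)-3-[(tert-butyldimethylsilyl)oxy]-19-[(tert-butyldiphenylsilyl)oxy]-13,14,15,16-tetranorlabd-8(17)-en-12-al | C=C1CC[C@@H]2[C@](C)(CO[Si](c3ccccc3)(c3ccccc3)C(C)(C)C)[C@H](O[Si](C)(C)C(C)(C)C)CC[C@@]2(C)[C@@H]1CC=O | intermediate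
22 | 3-bromofuran-2(5H)-one | O=C1OCC=C1Br | starting material
23 | (3R,4R,5S,9R,10S,12RS)-3-[(tert-butyldimethylsilyl)oxy]-19-[(tert-butyldiphenylsilyl)oxy]-12-hydroxylabda-8(17),13-dien-16,15-olide | C=C1CC[C@@H]2[C@](C)(CO[Si](c3ccccc3)(c3ccccc3)C(C)(C)C)[C@H](O[Si](C)(C)C(C)(C)C)CC[C@@]2(C)[C@@H]1CC(O)C1=CCOC1=O | intermediate
24 | (3R,4R,5S,9R,10R,11E)-3-[(tert-butyldimethylsilyl)oxy]-19-[(tert-butyldiphenylsilyl)oxy]labda-8(17),11,13-trien-16,15-olide | C=C1CC[C@@H]2[C@](C)(CO[Si](c3ccccc3)(c3ccccc3)C(C)(C)C)[C@H](O[Si](C)(C)C(C)(C)C)CC[C@@]2(C)[C@@H]1/C=C/C1=CCOC1=O | intermediate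
25 | (3R,4R,5S,9R,10R,11E)-3,19-dihydroxylabda-8(17),11,13-trien-16,15-olide | C=C1CC[C@@H]2[C@](C)(CO)[C@H](O)CC[C@@]2(C)[C@@H]1/C=C/C1=CCOC1=O | intermediate
26 | (3R,4R,5S,9R,10R,11E)-19-acetoxy-3-hydroxylabda-8(17),11,13-trien-16,15-olide | C=C1CC[C@@H]2[C@](C)(COC(C)=O)[C@H](O)CC[C@@]2(C)[C@@H]1/C=C/C1=CCOC1=O | target

Total step count: 18. Longest linear sequence: 14 steps (steps 1–6, then 11–18).

Steps most likely to fail

Step 11. Oxidative addition and transmetalation at the tetrasubstituted triflate carbon next to the quaternary C4 may be slow. The reversible hydrogen shifts of the triene may compete at the temperature the ring closure needs. The closure may also take place on the wrong face of C10, since the two C4 substituents differ only moderately in size. The fallback builds ring B by a Diels–Alder reaction instead; it sets out from 7 and returns at 24. Stille coupling of 7 with tributyl(vinyl)stannane (Pd(PPh3)4, LiCl, THF, 65 °C) gives the 1-vinylcyclohexene F1. A thermal Diels–Alder reaction of F1 with methyl but-2-ynoate (toluene, 130 °C, sealed) joins C7–C8 and C9–C10 and gives the cyclohexa-1,4-diene ester F2. MHAT hydrogenation of the C5=C6 bond (Mn(dpm)3, PhSiH3, i-PrOH) gives the trans-fused enoate F3. Kinetic deconjugation (LiN(iPr)2, THF/HMPA, −78 °C, then AcOH) moves the double bond to the exocyclic C8=C17 position, with protonation of C9 on the face opposite C20, and gives the ester F4. i-Bu2AlH (CH2Cl2, −78 °C) gives the aldehyde F5. A boryl Takai olefination (CrCl2, LiI, Cl2CHBpin, THF) gives the (E)-alkenylboronate F6. Suzuki coupling of F6 with 22 (Pd(PPh3)4, K3PO4, THF/H2O) returns to the route at 24.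

Step 13. The ylide may act only as a base on the hindered C8 ketone, so that the ketone is returned on work-up, or it may olefinate the C9 epimer before equilibration is complete. The fallback separates the two events and replaces the Wittig reaction by a Peterson olefination; it sets out from 18 and returns at 20. Equilibration of 18 with NaOMe in MeOH gives the ketone 19, which is isolated. Addition of Me3SiCH2Li with CeCl3 (THF, −78 °C) gives the β-hydroxysilane F7. KH in THF effects the Peterson elimination to 20.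

Step 15. The bromobutenolide may be reduced without addition (protodebromination or reductive dimerisation), or the organochromium may react through the γ-position of the lactone. The fallback uses a selenide-based aldol route; it sets out from 21 and returns at 23. Aldol addition of the lithium enolate of 3-(phenylselanyl)oxolan-2-one (LiN(iPr)2, THF, −78 °C) to 21 gives the selenide F8. Oxidation with H2O2/pyridine (CH2Cl2, 0 °C) and syn-elimination of the selenoxide, which should go into the ring and away from the carbinol carbon, returns to 23.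

Further compounds
F1 | step 11 | (5R,6R)-5-[(tert-butyldimethylsilyl)oxy]-6-{[(tert-butyldiphenylsilyl)oxy]methyl}-1-ethenyl-2,6-dimethylcyclohex-1-ene | CC1=C(C=C)[C@](C)(CO[Si](c2ccccc2)(c2ccccc2)C(C)(C)C)[C@H](O[Si](C)(C)C(C)(C)C)CC1
F2 | step 11 | methyl (3R,4R,10R)-3-[(tert-butyldimethylsilyl)oxy]-19-[(tert-butyldiphenylsilyl)oxy]-12,13,14,15,16-pentanorlabda-5,8-dien-11-oate | C1(C)CC=C2[C@](C)(CO[Si](c3ccccc3)(c3ccccc3)C(C)(C)C)[C@H](O[Si](C)(C)C(C)(C)C)CC[C@@]2(C)C=1C(=O)OC
F3 | step 11 | methyl (3R,4R,5S,10R)-3-[(tert-butyldimethylsilyl)oxy]-19-[(tert-butyldiphenylsilyl)oxy]-12,13,14,15,16-pentanorlabd-8-en-11-oate | C1(C)CC[C@@H]2[C@](C)(CO[Si](c3ccccc3)(c3ccccc3)C(C)(C)C)[C@H](O[Si](C)(C)C(C)(C)C)CC[C@@]2(C)C=1C(=O)OC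
F4 | step 11 | methyl (3R,4R,5S,9R,10R)-3-[(tert-butyldimethylsilyl)oxy]-19-[(tert-butyldiphenylsilyl)oxy]-12,13,14,15,16-pentanorlabd-8(17)-en-11-oate | C=C1CC[C@@H]2[C@](C)(CO[Si](c3ccccc3)(c3ccccc3)C(C)(C)C)[C@H](O[Si](C)(C)C(C)(C)C)CC[C@@]2(C)[C@@H]1C(=O)OC
F5 | step 11 | (3R,4R,5S,9R,10R)-3-[(tert-butyldimethylsilyl)oxy]-19-[(tert-butyldiphenylsilyl)oxy]-12,13,14,15,16-pentanorlabd-8(17)-en-11-al | C=C1CC[C@@H]2[C@](C)(CO[Si](c3ccccc3)(c3ccccc3)C(C)(C)C)[C@H](O[Si](C)(C)C(C)(C)C)CC[C@@]2(C)[C@@H]1C=O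
F6 | step 11 | (3R,4R,5S,9R,10R,11E)-3-[(tert-butyldimethylsilyl)oxy]-19-[(tert-butyldiphenylsilyl)oxy]-12-(4,4,5,5-tetramethyl-1,3,2-dioxaborolan-2-yl)-13,14,15,16-tetranorlabda-8(17),11-diene | C=C1CC[C@@H]2[C@](C)(CO[Si](c3ccccc3)(c3ccccc3)C(C)(C)C)[C@H](O[Si](C)(C)C(C)(C)C)CC[C@@]2(C)[C@@H]1/C=C/B4OC(C)(C)C(C)(C)O4
F7 | step 13 | (3R,4R,5S,8RS,9S,10R)-3-[(tert-butyldimethylsilyl)oxy]-19-[(tert-butyldiphenylsilyl)oxy]-12,12-dimethoxy-17-(trimethylsilyl)-13,14,15,16-tetranorlabdan-8-ol | C[Si](C)(C)CC1(O)CC[C@@H]2[C@](C)(CO[Si](c3ccccc3)(c3ccccc3)C(C)(C)C)[C@H](O[Si](C)(C)C(C)(C)C)CC[C@@]2(C)[C@@H]1CC(OC)OC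
F8 | step 15 | (3R,4R,5S,9R,10S,12RS,13RS)-3-[(tert-butyldimethylsilyl)oxy]-19-[(tert-butyldiphenylsilyl)oxy]-12-hydroxy-13-(phenylselanyl)labd-8(17)-en-16,15-olide | C=C1CC[C@@H]2[C@](C)(CO[Si](c3ccccc3)(c3ccccc3)C(C)(C)C)[C@H](O[Si](C)(C)C(C)(C)C)CC[C@@]2(C)[C@@H]1CC(O)C1([Se]c3ccccc3)CCOC1=O
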